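The readings were generated by integration with made-up constants; scatter was added.

Left-handed product is what I must count at 2.0 h in beta, theta, alpha and gamma, and these flasks differ from each other in their partner charge.

| flask | left-handed substrate | right-handed substrate | partner | free catalyst | racemization catalyst | added ligand | remark | time |
|---|---|---|---|---|---|---|---|---|
| autumn | 20 mM | 20 mM | 30 mM | 40 µM | 100 µM | 23 µM | run made earlier |  |
| winter | 20 mM | 20 mM | 260 mM | 40 µM | 100 µM | 23 µM | run made earlier |  |
| beta | 20 mM | 20 mM | 40.0 mM | 40 µM | 100 µM | 23 µM |  | 2.0 h |
| theta | 20 mM | 20 mM | 80.0 mM | 40 µM | 100 µM | 23 µM |  | 2.0 h |
| alpha | 20 mM | 20 mM | 150 mM | 40 µM | 100 µM | 23 µM |  | 2.0 h |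
| gamma | 20 mM | 20 mM | 300 mM | 40 µM | 100 µM | 23 µM |  | 2.0 h |

| autumn: time / min | autumn: left-handed product / % | winter: time / min | winter: left-handed product / % |
|---|---|---|---|
| 20.0 | 38 | 6.00 | 61 |
| 40.0 | 42 | 15.0 | 69 |
| 60.0 | 43 | 40.0 | 67 |
| 80.0 | 44 | 80.0 | 72 |

(each reading ± 1.5 percentage points)

- amount of left-handed product at the end, in percent of the left-handed substrate and right-handed substrate together charged for beta, theta, alpha, gamma, in this order
- how that number moves from the first to the last of them (falls all the way / falls, then rises / rises all the way / hardly changes / rises, then falls)

- free catalyst is single-handed; left-handed substrate and right-handed substrate are mirror images of each other, charged as a racemate, each of them at the stated concentration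
- the numbers in the tables scatter by 1.5 percentage points (one standard deviation)
- "hardly changes" means that all values lie within two and a half points (for a concentration: within two and a half percent of the largest)

Which number must I know well? Free catalyst, racemization catalyst and added ligand are charged alike in the earlier runs and the asked flasks, so what they do already sits inside the readings, and I need no figure for them. In autumn the time matters little: the reading moves 1 percentage point from 60.0 min to 80.0 min, less than the scatter of 1.5 points. The last autumn reading matters more, because one standard deviation there shifts my beta figure by 2 points. The winter level matters for the richer flasks.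

So the number is this. Autumn's last reading gives 0.587, and I call it the partner yield f, the left-handed product formed per unit of partner charged. As a first round I carry f unchanged: beta gets 58.7% and theta 117%. Going round again, I put these back. Beta lies below winter's level, the mean of its last three readings, 69.3%, so it stands, but theta's figure passes 100%, which asks for more left-handed product than the two substrates charged together allow. For theta, alpha and gamma I take winter's level instead, as an estimate from the one earlier run rich in partner, and my row rises and then stays level.

The forecast says 50%, 58%, 65% and 71%, with the shape "rises all the way", on the ground that “faster coupling at higher partner captures more substrate before activity dies”. It stands below my figure at beta and above my level at gamma.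

The flasks give 55.4%, 77.6%, 78.3% and 69.4%, and the shape is "rises, then falls".

    partner + free catalyst + left-handed substrate → free catalyst + left-handed product (k = 2.00 × 10⁵ M⁻² min⁻¹)
    partner + free catalyst + right-handed substrate → free catalyst + right-handed product (k = 21000 M⁻² min⁻¹)
    left-handed substrate + racemization catalyst ⇌ right-handed substrate + racemization catalyst, rate k3*[racemization catalyst]*[left-handed substrate] forward; the back reaction follows from the equilibrium constant (k = 1000 M⁻¹ min⁻¹)
    free catalyst + added ligand ⇌ idle complex (K = 3.90 × 10⁶ M⁻¹, k = 11000 M⁻¹ min⁻¹)
    partner → decomposed reagent (k = 0.0320 min⁻¹)

Beta's 55.4% is the figure to hold against f. At 2.00 h in beta, partner stands at 0.042% of its charge while 37% of the left-handed substrate remains, so partner is beta's limiting reagent. Beta's own partner yield is 0.554, a little less than f at 0.587. In theta, f gave 117% and the flask stores 77.6%, so theta's partner yield is 0.388, less than f.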